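**Plan**

- Feature: number the oxolane O1, C2, C3, C4, C5, with carbinol carbon Ca (S) on C3 and Cb (R) on C4. With Ca as a ketone, O1–C2–C3–Ca is a β-alkoxy ketone; with Cb as a nitro carbon, C4–Cb is the β,α pair of an α-aryl nitroalkene whose allylic carbon C5 already carries O1.
- Retrosynthesis: both carbinols go back to C=O (Cb further to CH–NO2). O1–C2 and C3–C4 are then cut together, leaving an aryl vinyl ketone and an (E)-3-aryl-3-nitroallyl alcohol. These are cut at Ca–C3 (vinyl Grignard), Cb–C4 (Henry) and aryl–Cb (nitromethylation).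
- Forward: the two halves are made separately (two and four steps) and joined in one domino step that closes the only ring. Ketone reduction, Nef reaction, second ketone reduction and debenzylation follow.
- Stereochemistry: C4 comes from the chiral squaramide in the ring closure, and C3 settles trans to it by enolisation. Ca and Cb come from the (S,S) and (R,R) forms of RuCl(p-cymene)(TsDPEN), used on two different ketones, so two equivalent carbonyls never have to be told apart.

Key step: step 7

Assumption: the squaramide pseudo-enantiomer that gives the (4S) series drawn is the one used, and the nitro-bearing carbon of the key-step product is drawn as one epimer although either serves, since the Nef step removes it.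

**Route**

Step 1
Reactants: 1 4-benzyloxy-3-methoxybenzaldehyde; 2 vinylmagnesium bromide
Product: 3 1-(4-benzyloxy-3-methoxyphenyl)prop-2-en-1-ol (racemic)
Conditions: 2 (1.2 equiv), THF, 0 °C; H2O quench
Reagents that add atoms: none
Why: Grignard 1,2-addition of the vinyl nucleophile to a non-enolisable aryl aldehyde gives the racemic allylic alcohol, whose stereocentre is removed in the next step.

Step 2
Reactants: 3 1-(4-benzyloxy-3-methoxyphenyl)prop-2-en-1-ol
Product: 4 1-(4-benzyloxy-3-methoxyphenyl)prop-2-en-1-one
Conditions: MnO2 (activated, excess), CH2Cl2, rt; used at once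
Reagents that add atoms: none
Why: Activated MnO2 oxidises benzylic–allylic alcohols selectively under neutral conditions, so the polymerisation-prone aryl vinyl ketone is formed without acid or base.

Step 3
Reactants: 5 1-benzyloxy-4-bromo-2-methoxybenzene; 6 nitromethane
Product: 7 1-benzyloxy-2-methoxy-4-(nitromethyl)benzene
Conditions: Pd2(dba)3 (tris(dibenzylideneacetone)dipalladium, 2.5 mol %), XPhos (6 mol %), Cs2CO3, 6 (10 equiv), 4 Å MS, 1,4-dioxane, 50 °C
Reagents that add atoms: none
Why: Cross-coupling of an aryl bromide with the nitronate of nitromethane at zerovalent palladium bearing a bulky biarylphosphine gives the arylnitromethane directly and avoids the nitrite-ester formation that electron-rich benzyl halides suffer with nitrite salts.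

Step 4
Reactants: 7 1-benzyloxy-2-methoxy-4-(nitromethyl)benzene; 8 (tert-butyldimethylsilyloxy)acetaldehyde
Product: 9 1-(4-benzyloxy-3-methoxyphenyl)-3-(tert-butyldimethylsilyloxy)-1-nitropropan-2-ol (racemic mixture of diastereomers)
Conditions: Et3N (0.2 equiv), THF, 0 °C → rt
Reagents that add atoms: none
Why: Henry reaction of the acidic benzylic nitronate with an unhindered α-silyloxy aldehyde under catalytic amine base; both diastereomers converge in the next step.

Step 5
Reactants: 9 1-(4-benzyloxy-3-methoxyphenyl)-3-(tert-butyldimethylsilyloxy)-1-nitropropan-2-ol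
Product: 11 tert-butyl{[(E)-3-(4-benzyloxy-3-methoxyphenyl)-3-nitroprop-2-en-1-yl]oxy}dimethylsilane, via secondary mesylate 10 (not isolated)
Conditions: MsCl (1.1 equiv), iPr2NEt (2.2 equiv), CH2Cl2, −40 → 0 °C
Reagents that add atoms: none
Why: Mesylation of the secondary alcohol and E1cB elimination through the benzylic nitronate give the conjugated nitroalkene, and the (E)-isomer (CH2OSi trans to NO2) should prevail because it frees the nitro group from allylic strain.

Step 6
Reactants: 11 tert-butyl{[(E)-3-(4-benzyloxy-3-methoxyphenyl)-3-nitroprop-2-en-1-yl]oxy}dimethylsilane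
Product: 12 (E)-3-(4-benzyloxy-3-methoxyphenyl)-3-nitroprop-2-en-1-ol
Conditions: aq. HF (48 %), MeCN, 0 °C
Reagents that add atoms: none
Why: Acidic fluoride cleaves the primary silyl ether without the basic conditions that would add nucleophiles to the nitroalkene or shift its double bond.

Step 7
Reactants: 4 1-(4-benzyloxy-3-methoxyphenyl)prop-2-en-1-one; 12 (E)-3-(4-benzyloxy-3-methoxyphenyl)-3-nitroprop-2-en-1-ol
Product: 14 (4-benzyloxy-3-methoxyphenyl){(3R,4S)-4-[(R)-(4-benzyloxy-3-methoxyphenyl)(nitro)methyl]oxolan-3-yl}methanone, via acyclic ether ketone 13 (not isolated)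
Conditions: N-[3,5-bis(trifluoromethyl)phenyl]squaramide derived from 9-amino-9-deoxyepiquinine or 9-amino-9-deoxyepiquinidine (10 mol %, pseudo-enantiomer giving the 4S oxolane), 4 Å MS, CH2Cl2, −20 °C → rt; 4 (1.0 equiv) added slowly to 12 (1.2 equiv)
Reagents that add atoms: none
Why: Proposed new method: the quinuclidine nitrogen of the catalyst acts as a general base for reversible addition of the hydroxyl of 12 to the unsubstituted β-carbon of enone 4 (O1–C2), and the enolate of ether 13 so formed is captured by the tethered nitroalkene, which the squaramide N–H pair holds through its nitro group, in an irreversible Michael addition that ends in a benzylic nitronate (C3–C4). The closest known reaction type is the bifunctional-squaramide domino oxa-Michael–Michael reaction that builds 3,4-disubstituted oxolanes from γ-hydroxy enones and nitroalkenes, and chromans from 2-(2-nitrovinyl)phenols; here the hydroxyl sits on the nitroalkene partner and the weakly acidic aryl ketone enolate is produced by the oxa-Michael step itself, not by deprotonation. The oxolane closes in the 5-exo-trig mode, the nitronate carbon staying outside the ring. C4 is fixed by the catalyst, which shields one face of the bound (E)-nitroalkene, C3 lies α to the ketone and settles trans to the C4 substituent by enolisation, and the nitro-bearing carbon arises on protonation of the nitronate and is of no consequence. The step needs O-addition to 4 in preference to the nitroalkene of a second molecule of 12, which the unhindered terminal CH2 of the vinyl ketone secures against the trisubstituted, aryl-twisted nitroalkene. It also needs ring closure to outrun addition of the product nitronate to more 4, which slow addition of 4 as the limiting component secures.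

Step 8
Reactants: 14 (4-benzyloxy-3-methoxyphenyl){(3R,4S)-4-[(R)-(4-benzyloxy-3-methoxyphenyl)(nitro)methyl]oxolan-3-yl}methanone
Product: 15 (S)-(4-benzyloxy-3-methoxyphenyl){(3R,4S)-4-[(R)-(4-benzyloxy-3-methoxyphenyl)(nitro)methyl]oxolan-3-yl}methanol
Conditions: RuCl(p-cymene)[(S,S)-TsDPEN] (2 mol %), HCO2H/Et3N (5:2), EtOAc, 30 °C
Reagents that add atoms: none
Why: Noyori asymmetric transfer hydrogenation: the (S,S) catalyst delivers hydride to the aryl ketone in the CH/π-controlled sense that turns acetophenone into the (S)-alcohol, which sets Ca as S under catalyst control, while the nitro group and benzyl ethers are inert to the Ru–H/N–H couple.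

Step 9
Reactants: 15 (S)-(4-benzyloxy-3-methoxyphenyl){(3R,4S)-4-[(R)-(4-benzyloxy-3-methoxyphenyl)(nitro)methyl]oxolan-3-yl}methanol
Product: 17 (4-benzyloxy-3-methoxyphenyl){(3R,4R)-4-[(S)-(4-benzyloxy-3-methoxyphenyl)(hydroxy)methyl]oxolan-3-yl}methanone, via sodium nitronate 16 (not isolated)
Conditions: NaOMe (1.05 equiv), MeOH, 0 °C; then Oxone (2KHSO5·KHSO4·K2SO4), Na2HPO4 buffer, H2O/MeOH, 0 °C → rt
Reagents that add atoms: potassium peroxymonosulfate (active component of Oxone), [K+].[O-]S(=O)(=O)OO
Why: Oxidative Nef reaction: methoxide converts the acidic benzylic nitro group into nitronate 16, whose C=N bond is oxidised by peroxymonosulfate to the ketone with loss of nitrite; the ketone appears only in buffered medium, which spares the benzyl ethers, the electron-rich rings and the alcohol, and the one centre made epimerisable (C4) prefers trans.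

Step 10
Reactants: 17 (4-benzyloxy-3-methoxyphenyl){(3R,4R)-4-[(S)-(4-benzyloxy-3-methoxyphenyl)(hydroxy)methyl]oxolan-3-yl}methanone
Product: 18 (S)-(4-benzyloxy-3-methoxyphenyl){(3R,4R)-4-[(R)-(4-benzyloxy-3-methoxyphenyl)(hydroxy)methyl]oxolan-3-yl}methanol
Conditions: RuCl(p-cymene)[(R,R)-TsDPEN] (2 mol %), HCO2H/Et3N (5:2), EtOAc, 30 °C
Reagents that add atoms: none
Why: The same Noyori transfer hydrogenation with the enantiomeric catalyst sets Cb as R; the free hydroxyl is tolerated, and the hemiketal that could mask the ketone would be a strained trans-fused bicycle and should not form.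

Step 11
Reactants: 18 (S)-(4-benzyloxy-3-methoxyphenyl){(3R,4R)-4-[(R)-(4-benzyloxy-3-methoxyphenyl)(hydroxy)methyl]oxolan-3-yl}methanol
Product: 19 4-[(S)-hydroxy{(3R,4R)-4-[(R)-hydroxy(4-hydroxy-3-methoxyphenyl)methyl]oxolan-3-yl}methyl]-2-methoxyphenol (CNP0157038.2)
Conditions: H2 (1 atm), Pd/C (palladium on carbon, 10 wt %), EtOAc, rt; stopped when both benzyl ethers are consumed
Reagents that add atoms: none
Why: Hydrogenolysis of aryl benzyl ethers over Pd/C is much faster than C–O hydrogenolysis of secondary benzylic alcohols in neutral ethyl acetate, so both phenols are freed without touching the four stereocentres.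

**Compound list**

1 | 4-benzyloxy-3-methoxybenzaldehyde | COc1cc(C=O)ccc1OCc1ccccc1 | starting material
2 | vinylmagnesium bromide | C=C[Mg]Br | starting material
3 | 1-(4-benzyloxy-3-methoxyphenyl)prop-2-en-1-ol (racemic) | C=CC(O)c1ccc(OCc2ccccc2)c(OC)c1 | intermediate
4 | 1-(4-benzyloxy-3-methoxyphenyl)prop-2-en-1-one | C=CC(=O)c1ccc(OCc2ccccc2)c(OC)c1 | intermediate
5 | 1-benzyloxy-4-bromo-2-methoxybenzene | COc1cc(Br)ccc1OCc1ccccc1 | starting material
6 | nitromethane | C[N+](=O)[O-] | starting material
7 | 1-benzyloxy-2-methoxy-4-(nitromethyl)benzene | COc1cc(C[N+](=O)[O-])ccc1OCc1ccccc1 | intermediate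
8 | (tert-butyldimethylsilyloxy)acetaldehyde | CC(C)(C)[Si](C)(C)OCC=O | starting material
9 | 1-(4-benzyloxy-3-methoxyphenyl)-3-(tert-butyldimethylsilyloxy)-1-nitropropan-2-ol (mixture of diastereomers) | COc1cc(C(C(O)CO[Si](C)(C)C(C)(C)C)[N+](=O)[O-])ccc1OCc1ccccc1 | intermediate
10 | 1-(4-benzyloxy-3-methoxyphenyl)-3-(tert-butyldimethylsilyloxy)-1-nitropropan-2-yl methanesulfonate | COc1cc(C(C(CO[Si](C)(C)C(C)(C)C)OS(C)(=O)=O)[N+](=O)[O-])ccc1OCc1ccccc1 | intermediate (not isolated)
11 | tert-butyl{[(E)-3-(4-benzyloxy-3-methoxyphenyl)-3-nitroprop-2-en-1-yl]oxy}dimethylsilane | CC(C)(C)[Si](C)(C)OC/C=C(/[N+](=O)[O-])c1ccc(OCc2ccccc2)c(OC)c1 | intermediate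
12 | (E)-3-(4-benzyloxy-3-methoxyphenyl)-3-nitroprop-2-en-1-ol | OC/C=C(/[N+](=O)[O-])c1ccc(OCc2ccccc2)c(OC)c1 | intermediate
13 | 1-(4-benzyloxy-3-methoxyphenyl)-3-{[(E)-3-(4-benzyloxy-3-methoxyphenyl)-3-nitroprop-2-en-1-yl]oxy}propan-1-one | COc1cc(C(=O)CCOC/C=C(/[N+](=O)[O-])c2ccc(OCc3ccccc3)c(OC)c2)ccc1OCc1ccccc1 | intermediate (not isolated)
14 | (4-benzyloxy-3-methoxyphenyl){(3R,4S)-4-[(R)-(4-benzyloxy-3-methoxyphenyl)(nitro)methyl]oxolan-3-yl}methanone | COc1cc(C(=O)[C@H]2COC[C@@H]2[C@@H]([N+](=O)[O-])c2ccc(OCc3ccccc3)c(OC)c2)ccc1OCc1ccccc1 | intermediate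
15 | (S)-(4-benzyloxy-3-methoxyphenyl){(3R,4S)-4-[(R)-(4-benzyloxy-3-methoxyphenyl)(nitro)methyl]oxolan-3-yl}methanol | COc1cc([C@@H](O)[C@H]2COC[C@@H]2[C@@H]([N+](=O)[O-])c2ccc(OCc3ccccc3)c(OC)c2)ccc1OCc1ccccc1 | intermediate
16 | sodium nitronate of 15 (C=N(O)O− Na+ at the former nitro carbon; carbinol S, ring 3R,4S) | COc1cc([C@@H](O)[C@H]2COC[C@@H]2C(=[N+]([O-])[O-])c2ccc(OCc3ccccc3)c(OC)c2)ccc1OCc1ccccc1.[Na+] | intermediate (not isolated)
17 | (4-benzyloxy-3-methoxyphenyl){(3R,4R)-4-[(S)-(4-benzyloxy-3-methoxyphenyl)(hydroxy)methyl]oxolan-3-yl}methanone | COc1cc([C@@H](O)[C@H]2COC[C@@H]2C(=O)c2ccc(OCc3ccccc3)c(OC)c2)ccc1OCc1ccccc1 | intermediate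
18 | (S)-(4-benzyloxy-3-methoxyphenyl){(3R,4R)-4-[(R)-(4-benzyloxy-3-methoxyphenyl)(hydroxy)methyl]oxolan-3-yl}methanol | COc1cc([C@@H](O)[C@H]2COC[C@@H]2[C@@H](O)c2ccc(OCc3ccccc3)c(OC)c2)ccc1OCc1ccccc1 | intermediate
19 | 4-[(S)-hydroxy{(3R,4R)-4-[(R)-hydroxy(4-hydroxy-3-methoxyphenyl)methyl]oxolan-3-yl}methyl]-2-methoxyphenol | COc1cc([C@@H](O)[C@H]2COC[C@@H]2[C@@H](O)c2ccc(O)c(OC)c2)ccc1O | target

**Step count and risks**

Total step count: 11. Longest linear sequence: 9 steps (steps 3 to 11, from 5 to 19).

Steps most likely to fail: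

1. Step 7. Proton transfer to the enolate may outpace C–C bond formation, so that the sequence stops at or reverts from the acyclic ether. The amine may also trigger oligomerisation of the vinyl ketone or a 1,3-proton shift in the γ-hydroxy nitroalkene, and facial discrimination at C4 may be weak. The fallback sets out from 4 and 12 and separates the two bond formations with known chemistry. A Brønsted acid (Tf2NH, 5 mol %, CH2Cl2, 0 °C) catalyses oxa-Michael addition of the alcohol to the vinyl ketone and gives ether 13, this time isolated. Ether 13 is then cyclised with a chiral primary amine–thiourea derived from trans-cyclohexane-1,2-diamine and benzoic acid as co-catalyst in toluene. The enamine of the aryl ketone adds 5-exo-trig to the thiourea-bound nitroalkene, and the route is rejoined at 14. No compound outside the list is made (F0).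

2. Step 8. The C3 centre next to the carbonyl may oppose the catalyst and erode facial selectivity, and hydride transfer to a hindered, electron-rich aryl ketone may be slow. The fallback sets out from 14 and gives up catalyst control. NaBH4 in MeOH/THF at −20 °C should give 15 together with its carbinol epimer, (R)-(4-benzyloxy-3-methoxyphenyl){(3R,4S)-4-[(R)-(4-benzyloxy-3-methoxyphenyl)(nitro)methyl]oxolan-3-yl}methanol F1. The two diastereomers are separated on silica, and F1 is oxidised back to 14 with Dess–Martin periodinane and recycled. The route is rejoined at 15.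

3. Step 9. Oxidation of the hindered nitronate may be incomplete, the electron-rich rings may be attacked by the oxidant, and base may epimerise C4 and drain the material into a cis-fused hemiketal. The fallback sets out from 15 through nitronate 16 and replaces oxidation by a reductive Nef reaction. Aqueous TiCl3 (trivalent titanium) buffered with NH4OAc reduces the nitronate to the oxime (S)-(4-benzyloxy-3-methoxyphenyl){(3R,4S)-4-[(4-benzyloxy-3-methoxyphenyl)(hydroxyimino)methyl]oxolan-3-yl}methanol F2. Further reduction gives the N–H imine (S)-(4-benzyloxy-3-methoxyphenyl){(3R,4S)-4-[(4-benzyloxy-3-methoxyphenyl)carbonimidoyl]oxolan-3-yl}methanol F3, which is hydrolysed in the same flask at about pH 5. The route is rejoined at 17.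

Further compounds
F0 | step 7 | none | none
F1 | step 8 | (R)-(4-benzyloxy-3-methoxyphenyl){(3R,4S)-4-[(R)-(4-benzyloxy-3-methoxyphenyl)(nitro)methyl]oxolan-3-yl}methanol | COc1cc([C@H](O)[C@H]2COC[C@@H]2[C@@H]([N+](=O)[O-])c2ccc(OCc3ccccc3)c(OC)c2)ccc1OCc1ccccc1
F2 | step 9 | (S)-(4-benzyloxy-3-methoxyphenyl){(3R,4S)-4-[(4-benzyloxy-3-methoxyphenyl)(hydroxyimino)methyl]oxolan-3-yl}methanol (E/Z mixture) | COc1cc([C@@H](O)[C@H]2COC[C@@H]2C(=NO)c2ccc(OCc3ccccc3)c(OC)c2)ccc1OCc1ccccc1
F3 | step 9 | (S)-(4-benzyloxy-3-methoxyphenyl){(3R,4S)-4-[(4-benzyloxy-3-methoxyphenyl)carbonimidoyl]oxolan-3-yl}methanol | COc1cc([C@@H](O)[C@H]2COC[C@@H]2C(=N)c2ccc(OCc3ccccc3)c(OC)c2)ccc1OCc1ccccc1
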